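Start at the early times of the autumn flask and build it up one process at a time.

the same everywhere: gas 0.48 mM (held)
- autumn: substrate 10 mM; solid second nucleophile 18 mM; the very flask that is asked about, followed so far
- midnight: substrate 20 mM; solid second nucleophile 18 mM; run made earlier
- flask: substrate 10 mM; solid second nucleophile 18.0 mM; time 5.0 min

autumn run (percent of the substrate charged)

| time / s | other capture product / % | target / % |
|---|---|---|
| 10.0 | 0.5 | 45.8 |
| 20.0 | 1.1 | 69.1 |
| 30.0 | 1.6 | 80.6 |
| 60.0 | 0.8 | 89.2 |
| 120 | 1.9 | 82.4 |

midnight run (percent of the substrate charged)

| time / min | other capture product / % | target / % |
|---|---|---|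
| 0.333 | 1.3 | 69.2 |
| 0.833 | 1.1 | 88.8 |
| 1.50 | 1.8 | 87.0 |
| 2.50 | 2.4 | 78.7 |
| 4.00 | 1.3 | 67.4 |

(standard deviation of a reading: 0.3 percentage points)

- ratio of other capture product to target at 1.0 s
- ratio of other capture product to target at 5.0 min
- which of other capture product and target there is more of at 5.0 min

- at the start none of the solid second nucleophile is in solution
- at the start none of the gas is in solution

Begin with the main step by itself: substrate becomes target, and in the autumn run the target's fraction of the charge climbs to 89.2% at 60.0 s. This step gives a curve that rises and stays up.

Now add the loss that the readings show. In the midnight run the target falls from 87.0% at 1.50 min to 78.7% at 2.50 min and 67.4% at 4.00 min. Take logarithms of these falls: the two stretches give 0.100 /min and 0.103 /min, the same within scatter. A steady fractional fall fits a target that meets a partner of unchanging concentration, the pseudo-first-order case, and I take that partner to be dissolved second nucleophile, topped up from the solid. Call the fraction of target lost per minute the loss constant, read between the outer readings as 0.102 /min. Both runs were charged with 18 mM of solid, so I assume the same partner level in each; apply the constant to the autumn reading of 82.4% at 120 s, and the autumn target at 5.0 min comes to 60.7%.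

Then add the side capture. The last three autumn readings of other capture product scatter without trend around 1.43%, so my ratio at 5.0 min is 0.0236, with the target ahead. At 1.0 s I expect less than the ratio of 0.0109 read at 10.0 s; at the start none of the solid is in solution.

The forecast gives 0.012 early and 0.028 late, higher than my late ratio, with target ahead, and says that the side product “neither feeds on the target nor catches up”.

The flask gives 0.00830 at 1.0 s and 0.0232 at 5.0 min; target leads, at 61.0% against 1.41%.

    substrate ⇌ intermediate (K = 0.220, k = 0.0650 /s)
    first nucleophile + intermediate → target (k = 24000 /M/s)
    second nucleophile + intermediate → other capture product (k = 47.0 /M/s)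
    solid second nucleophile ⇌ second nucleophile, rate k4*(cs4 - [second nucleophile]) while solid is left; crystals form when [second nucleophile] > cs4 (solubility = 3.60 mM, k = 1.70 /s)
    second nucleophile + target → over-reaction product (k = 0.470 /M/s)
    gas ⇌ first nucleophile, rate k6*(csat - [first nucleophile]) (kL = 58.0 /s)

In the flask, second nucleophile stands at 3.59 mM at 2.50 min and 3.59 mM at 5.00 min, while target falls from 78.6% to 61.0%, a loss constant of 0.101 /min. Now take the neighbouring flask, charged with 4.5 mM of solid second nucleophile, 0.450 equiv to substrate. At 5.00 min its undissolved solid stands at 0% of its charge, and the 33% of the charge still there, solid or dissolved, is second nucleophile in solution at 1.50 mM. Scale the loss constant by that concentration, and it is 0.0426 /min at that time. At that time the neighbouring flask holds 70.0% target, and its ratio is 0.0202.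

The runs are calculated with made-up constants; noise was put on by code.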